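**Assumption:** arteminorin C has no stereocentre, and its 3,3' axis is flanked only by C4–H and C2=O, so it rotates freely. The molecule is therefore achiral and there is no enantiomer to control.

## Retrosynthetic overview
1. The target is the bis-lactone of an unsymmetrical 2,3-bis(2-hydroxybenzylidene)succinic acid. The 3–3' bond is therefore bought in as the C2–C3 bond of a succinate, and no biaryl coupling is needed.
2. Last disconnection, after acetate removal: the O1–C2 and C3=C4 bonds of the isofraxidin pyranone. This gives a Perkin–Oglialoro condensation of 2,4-dihydroxy-3,5-dimethoxybenzaldehyde with esculetin-3-acetic acid.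
3. The aldehyde comes from syringaldehyde by C2 bromination and Cu-mediated hydroxylation.
4. Esculetin-3-acetic acid comes from a Pechmann condensation of benzene-1,2,4-triol with diethyl 2-formylsuccinate.
5. Ring order: the esculetin pyranone is formed first (Pechmann) and the isofraxidin pyranone last (Perkin).

## Forward route

**Step 1**
Reactants: 1, syringaldehyde (4-hydroxy-3,5-dimethoxybenzaldehyde)
Product: 2, 2-bromo-4-hydroxy-3,5-dimethoxybenzaldehyde
Conditions: Br2 (1.05 equiv), CHCl3, 0 °C → rt, 3 h
Reagents that add atoms: bromine, BrBr
Why: In this electrophilic aromatic bromination both positions ortho to the OH are blocked, and the symmetry-equivalent C2/C6 lie ortho/para to the two OMe groups, so one monobromide forms; no stereocentre is created.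

**Step 2**
Reactants: 2, 2-bromo-4-hydroxy-3,5-dimethoxybenzaldehyde
Product: 3, 2,4-dihydroxy-3,5-dimethoxybenzaldehyde
Conditions: aq. NaOH (8 equiv), Cu powder (10 mol %), H2O, reflux, N2, 24 h; then HCl to pH 2
Reagents that add atoms: sodium hydroxide, [Na+].[OH-]
Why: This is an Ullmann-type Cu-catalysed hydroxylation assisted by the ortho-formyl group, in which the para-phenoxide makes the CHO a vinylogous carboxylate and so suppresses Cannizzaro chemistry (same manifold as 5-bromovanillin → 5-hydroxyvanillin).

**Step 3**
Reactants: 4, benzene-1,2,4-triol; 5, diethyl 2-formylsuccinate (racemic/enolised)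
Product: 6, (6,7-dihydroxy-2-oxo-2H-chromen-3-yl)acetic acid (esculetin-3-acetic acid)
Conditions: 75 % H2SO4, N2, 0 °C → rt, 12 h; then dilute with H2O to about 20 % H2SO4, reflux, 3 h (one pot); cool and filter
Reagents that add atoms: diethyl 2-formylsuccinate, CCOC(=O)CC(C=O)C(=O)OCC; water, O
Why: In this Pechmann condensation the formyl carbon attacks C5 of the triol (para to 2-OH, ortho to 4-OH, as in the classical esculetin synthesis), the 4-OH lactonises on the α-ester (six-membered ring preferred over seven), and the side-chain ester is hydrolysed on dilution and heating, while the stereocentre of 5 becomes sp2.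

**Step 4**
Reactants: 3, 2,4-dihydroxy-3,5-dimethoxybenzaldehyde (1.0 equiv); 6, esculetin-3-acetic acid (1.1 equiv)
Product: 7, arteminorin C triacetate [3-(6,7-diacetoxy-2-oxo-2H-chromen-3-yl)-6,8-dimethoxy-2-oxo-2H-chromen-7-yl acetate]
Conditions: Ac2O (solvent), Et3N (4 equiv), 110 °C, N2, 12 h; pour onto ice and filter
Reagents that add atoms: acetic anhydride, CC(=O)OC(C)=O (three acetyl groups)
Why: In this Perkin–Oglialoro condensation the mixed anhydride of 6 enolises at its arylacetic-type CH2, adds to the CHO of 3, dehydrates and lactonises onto the 2-O to close the second pyranone, while the three remaining phenols are acetylated in situ, which shields the catechol from oxidation.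

**Step 5**
Reactants: 7, arteminorin C triacetate
Product: 8, arteminorin C (7,6',7'-trihydroxy-6,8-dimethoxy-3,3'-bichromene-2,2'-dione)
Conditions: 2 M aq. HCl/MeOH (1:3), reflux, N2, 3 h; cool and filter
Reagents that add atoms: none
Why: This acid-catalysed transesterification/hydrolysis removes the labile aryl acetates, while the aryl methyl ethers are inert, the coumarin lactones re-close if opened, and the catechol is stable in acid.

## Compound list
1 | syringaldehyde | COc1cc(C=O)cc(OC)c1O | starting material
2 | 2-bromo-4-hydroxy-3,5-dimethoxybenzaldehyde | COc1cc(C=O)c(Br)c(OC)c1O | intermediate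
3 | 2,4-dihydroxy-3,5-dimethoxybenzaldehyde | COc1cc(C=O)c(O)c(OC)c1O | intermediate
4 | benzene-1,2,4-triol | Oc1ccc(O)c(O)c1 | starting material
5 | diethyl 2-formylsuccinate (racemic) | CCOC(=O)CC(C=O)C(=O)OCC | starting material
6 | (6,7-dihydroxy-2-oxo-2H-chromen-3-yl)acetic acid | OC(=O)Cc1cc2cc(O)c(O)cc2oc1=O | intermediate
7 | arteminorin C triacetate | COc1cc2cc(-c3cc4cc(OC(C)=O)c(OC(C)=O)cc4oc3=O)c(=O)oc2c(OC)c1OC(C)=O | intermediate
8 | arteminorin C (achiral) | COc1cc2cc(-c3cc4cc(O)c(O)cc4oc3=O)c(=O)oc2c(OC)c1O | target

## Summary
Total step count: 5. The route is convergent.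
Longest linear sequence: 4 (1 → 2 → 3 → 7 → 8).

**Steps most likely to fail, with fallbacks**
1. **Step 2.** The bromide is di-ortho-substituted, and hydrodebromination back to 1 or air oxidation can compete. This fallback also bypasses any ipso-bromodeformylation in Step 1.
   - Drop the halide route and protect 1 as its 4-O-MOM ether.
   - Form the α-amino alkoxide in situ with lithium N,N,N'-trimethylethylenediamide, then carry out directed ortho-lithiation with n-BuLi.
   - Quench with B(OMe)3, then H2O2, to install the 2-OH.
   - The MOM group survives Step 4 and is cleaved in the HCl/MeOH of Step 5.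
2. **Step 3.** The triol may oxidise or sulfonate, and the formyl ester may decompose in strong acid.
   - Build 6 from the aldehyde oxidation level instead.
   - Condense commercial 2,4,5-trihydroxybenzaldehyde with succinic anhydride and sodium succinate in a Perkin-type reaction to give the coumarin-3-acetic acid.
   - Cleave the O-acyl groups with acid.
3. **Step 4.** Competing reactions are the simple Perkin reaction with Ac2O, which gives isofraxidin acetate, and Dakin–West-type ketone formation from 6. The 2-OH of 3 is also hindered.
   - Form the 3–3' bond by cross-coupling instead.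
   - Prepare 3-bromo-7-acetoxy-6,8-dimethoxycoumarin, either from commercial isofraxidin (Ac2O, then Br2/NaOAc addition–elimination) or from 3 with Ph3P=C(Br)CO2Et.
   - Couple it in a Suzuki–Miyaura reaction with 6,7-bis(MOM-oxy)coumarin-3-Bpin, made from esculetin by MOM protection, C3 bromination and Miyaura borylation.
   - Finish with global deprotection in HCl/MeOH.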